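**Plan**

- Numbering: C1 lactone carbonyl, C2, carbinol C3, alkene C4(Me)=C5, C6(Me), C7(OH), C8, ketone C9, C10(OMe), Z,Z-diene C11=C12–C13=C14(Me), benzylic C15 on the phenol ring.
- Enabling feature: in the 20-membered lactone ring, C3 is an allylic carbinol between the C2 methylene of the C1 ester and the sp2 carbon C4 of the Z-trisubstituted C4=C5 alkene. It is therefore the adduct of a 3-oxopropanoate aldehyde and a Z-alkenyl metal.
- Cuts, in order: C3–C4 (ring, Nozaki–Hiyama–Kishi), benzylic ester O–C1, C4=C5 (iodoethylidene Wittig), C12–C13 (Sonogashira, then semireduction), C9–C10 (methoxyallylboration), C6–C7 (Evans aldol), C15–aryl (copper-catalysed allylation).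
- Forward: fragment A (arene plus C13–C15 Z-alkenyl iodide, steps 1–4) and fragment B (C5–C12 alkyne, steps 5–13) are joined. The diene, the C4 iodide and the C1–C3 ester follow, then the macrocycle is closed and C9 is oxidised last.
- Stereochemistry: C6/C7 from the Evans auxiliary; C10 from the isopinocampheylborane (C9 is set with it and later erased); C3 from the chiral ligand on chromium. The Z alkenes come from anti-carbomagnesiation, zinc semireduction and the Stork–Zhao-type ylide.

Key step: step 22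

Remark: the oxazoline–sulfonamide ligand antipode that directs the alkenylchromium to the Re face of the C3 aldehyde is the one used.

Step 1
Reactants: 1 methyl 3-hydroxy-5-iodobenzoate
Product: 2 methyl 3-((tert-butyldimethylsilyl)oxy)-5-iodobenzoate
Conditions: TBSCl, imidazole, DMF, rt
Reagents that add atoms: tert-butyldimethylsilyl chloride, CC(C)(C)[Si](C)(C)Cl
Why: Imidazole-promoted silylation masks the acidic phenol before the Grignard step, and the aryl silyl ether should last until the final fluoride step.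

Step 2
Reactants: 3 prop-2-yn-1-ol
Product: 5 (Z)-3-iodo-2-methylprop-2-en-1-ol, via alkenylmagnesium alkoxide 4 (not isolated)
Conditions: MeMgBr (2.5 equiv), CuI (10 mol %), THF, −10 °C to rt; then I2, −10 °C
Reagents that add atoms: methylmagnesium bromide, C[Mg]Br; iodine, II
Why: Copper-catalysed anti-carbomagnesiation of the propargylic alkoxide puts methyl on C2 and magnesium on C3 in an oxygen-chelated array, and iodinolysis with retention leaves iodine cis to CH2OH, the geometry needed for C13=C14.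

Step 3
Reactants: 5 (Z)-3-iodo-2-methylprop-2-en-1-ol
Product: 6 (Z)-3-bromo-1-iodo-2-methylprop-1-ene
Conditions: CBr4, PPh3, CH2Cl2, 0 °C
Reagents that add atoms: carbon tetrabromide, BrC(Br)(Br)Br
Why: Appel bromination of the primary allylic alcohol is neutral and should leave the alkenyl iodide and its geometry untouched.

Step 4
Reactants: 2 methyl 3-((tert-butyldimethylsilyl)oxy)-5-iodobenzoate; 6 (Z)-3-bromo-1-iodo-2-methylprop-1-ene
Product: 8 methyl (Z)-3-((tert-butyldimethylsilyl)oxy)-5-(3-iodo-2-methylallyl)benzoate, via arylmagnesium chloride 7 (not isolated)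
Conditions: iPrMgCl·LiCl, THF, −40 °C; then Li2CuCl4 (5 mol %), 6, −40 to −10 °C
Reagents that add atoms: none
Why: Iodine–magnesium exchange of the ester-bearing aryl iodide at −40 °C, then copper-catalysed SN2 allylic substitution at the primary bromide; the γ-carbon is an iodo-substituted sp2 centre, so α-attack should prevail and the Z-alkenyl iodide is kept.

Step 5
Reactants: 9 (R)-4-benzyl-3-propionyloxazolidin-2-one; 10 3-((tert-butyldimethylsilyl)oxy)propanal
Product: 12 (R)-4-benzyl-3-[(2R,3S)-5-((tert-butyldimethylsilyl)oxy)-3-hydroxy-2-methylpentanoyl]oxazolidin-2-one, via Z-boron enolate 11 (not isolated)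
Conditions: Bu2BOTf, iPr2NEt, CH2Cl2, −78 to 0 °C; then pH 7 buffer, MeOH, H2O2
Reagents that add atoms: none
Why: Evans syn-aldol: the Z-dibutylboron enolate reacts through a chair Zimmerman–Traxler transition state on the face away from the benzyl group of the (R)-auxiliary, which sets C6 and C7 syn in the required absolute sense.

Step 6
Reactants: 12 the aldol imide
Product: 13 (2R,3S)-5-((tert-butyldimethylsilyl)oxy)-3-hydroxy-N-methoxy-N,2-dimethylpentanamide
Conditions: MeNHOMe·HCl, AlMe3, THF, −20 to 0 °C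
Reagents that add atoms: N,O-dimethylhydroxylamine hydrochloride, CNOC.Cl
Why: Aluminium-amide transamidation (Weinreb amide formation) releases the auxiliary and leaves C5 as a latent aldehyde that tolerates ozone, carbonate and palladium.

Step 7
Reactants: 13 the hydroxy Weinreb amide
Product: 14 (2R,3S)-3,5-bis((tert-butyldimethylsilyl)oxy)-N-methoxy-N,2-dimethylpentanamide
Conditions: TBSOTf, 2,6-lutidine, CH2Cl2, −78 °C
Reagents that add atoms: tert-butyldimethylsilyl triflate, CC(C)(C)[Si](C)(C)OS(=O)(=O)C(F)(F)F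
Why: Silyl triflate silylation protects the C7 carbinol as a TBS ether that should survive to the last step.

Step 8
Reactants: 14 the bis-silyl ether
Product: 15 (2R,3S)-3-((tert-butyldimethylsilyl)oxy)-5-hydroxy-N-methoxy-N,2-dimethylpentanamide
Conditions: camphorsulfonic acid (cat.), MeOH/CH2Cl2, 0 °C
Reagents that add atoms: none
Why: Acid-catalysed methanolysis removes the unhindered primary TBS ether much faster than the secondary one (selective desilylation).

Step 9
Reactants: 15 the primary alcohol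
Product: 16 (2R,3S)-3-((tert-butyldimethylsilyl)oxy)-N-methoxy-N,2-dimethyl-5-oxopentanamide
Conditions: Dess–Martin periodinane, CH2Cl2, rt
Reagents that add atoms: none
Why: Dess–Martin oxidation gives the β-silyloxy aldehyde under near-neutral conditions that should not cause β-elimination.

Step 10
Reactants: 16 the C9 aldehyde
Product: 17 (2R,3S,5R,6R)-3-((tert-butyldimethylsilyl)oxy)-5-hydroxy-N,6-dimethoxy-N,2-dimethyloct-7-enamide
Conditions: allyl methyl ether, s-BuLi, THF, −78 °C; (−)-Ipc2BOMe; BF3·OEt2; then 16, −78 °C; ethanolamine work-up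
Reagents that add atoms: allyl methyl ether, COCC=C
Why: Brown (Z)-γ-methoxyallylboration: the chair transition state of the Z-allylborane gives the syn methoxy alcohol, and the isopinocampheyl groups from (+)-α-pinene direct attack to the Si face of the aldehyde, which sets C10 as R (and C9 as R, a centre oxidised later).

Step 11
Reactants: 17 the methoxy alcohol
Product: 18 (2R,3S,5R,6R)-3-((tert-butyldimethylsilyl)oxy)-N,6-dimethoxy-N,2-dimethyl-5-((triethylsilyl)oxy)oct-7-enamide
Conditions: TESOTf, 2,6-lutidine, CH2Cl2, −78 °C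
Reagents that add atoms: triethylsilyl triflate, CC[Si](CC)(CC)OS(=O)(=O)C(F)(F)F
Why: Silylation with the triethylsilyl group marks the C9 hydroxyl as the one that mild acid can later free in the presence of the TBS ethers.

Step 12
Reactants: 18 the terminal alkene
Product: 20 (2R,3S,5R,6S)-3-((tert-butyldimethylsilyl)oxy)-N,6-dimethoxy-N,2-dimethyl-7-oxo-5-((triethylsilyl)oxy)heptanamide, via secondary ozonide 19 (not isolated)
Conditions: O3, CH2Cl2, −78 °C; then PPh3, −78 °C to rt
Reagents that add atoms: ozone, [O-][O+]=O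
Why: Ozonolysis of the only alkene with reductive work-up gives the α-methoxy aldehyde without touching C10.

Step 13
Reactants: 20 the C11 aldehyde
Product: 21 (2R,3S,5R,6R)-3-((tert-butyldimethylsilyl)oxy)-N,6-dimethoxy-N,2-dimethyl-5-((triethylsilyl)oxy)oct-7-ynamide
Conditions: dimethyl (1-diazo-2-oxopropyl)phosphonate, K2CO3, MeOH, 0 °C to rt
Reagents that add atoms: dimethyl (1-diazo-2-oxopropyl)phosphonate, COP(=O)(OC)C(=[N+]=[N-])C(C)=O
Why: Ohira–Bestmann homologation (Seyferth–Gilbert type) turns the aldehyde into the terminal alkyne under mild carbonate conditions that normally preserve α-alkoxy stereocentres.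

Step 14
Reactants: 22 methyl 3-hydroxypropanoate
Product: 23 methyl 3-((triethylsilyl)oxy)propanoate
Conditions: TESCl, imidazole, CH2Cl2, 0 °C
Reagents that add atoms: chlorotriethylsilane, CC[Si](Cl)(CC)CC
Why: Routine silylation of a primary alcohol gives the masked C3 oxygen of the C1–C3 unit.

Step 15
Reactants: 23 methyl 3-((triethylsilyl)oxy)propanoate
Product: 24 3-((triethylsilyl)oxy)propanoic acid
Conditions: LiOH, THF/H2O, 0 °C; then NaHSO4 to pH 4
Reagents that add atoms: lithium hydroxide, [Li+].[OH-]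
Why: Saponification of the methyl ester at 0 °C with careful acidification gives the acid partner while the base-stable silyl ether is kept.

Step 16
Reactants: 8 the Z-alkenyl iodide (fragment A); 21 the alkyne (fragment B)
Product: 25 methyl 3-((tert-butyldimethylsilyl)oxy)-5-[(2Z,6R,7R,9S,10R)-9-((tert-butyldimethylsilyl)oxy)-6-methoxy-11-(methoxy(methyl)amino)-2,10-dimethyl-11-oxo-7-((triethylsilyl)oxy)undec-2-en-4-yn-1-yl]benzoate
Conditions: Pd(PPh3)2Cl2 (5 mol %), CuI (10 mol %), Et3N, THF, rt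
Reagents that add atoms: none
Why: Sonogashira coupling of the Z-alkenyl iodide with the terminal alkyne proceeds with retention of alkene geometry and forms the C12–C13 bond.

Step 17
Reactants: 25 the enyne
Product: 26 methyl 3-((tert-butyldimethylsilyl)oxy)-5-[(2Z,4Z,6R,7R,9S,10R)-9-((tert-butyldimethylsilyl)oxy)-6-methoxy-11-(methoxy(methyl)amino)-2,10-dimethyl-11-oxo-7-((triethylsilyl)oxy)undeca-2,4-dien-1-yl]benzoate
Conditions: Zn dust activated with Cu(OAc)2 and AgNO3, MeOH/H2O, 40 °C
Reagents that add atoms: none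
Why: Zinc (copper/silver couple) semireduction of the conjugated enyne (Boland-type reduction) adds hydrogen cis and should give the Z alkene at C11=C12 without over-reduction.

Step 18
Reactants: 26 the Z,Z-diene
Product: 27 (2R,3S,5R,6R,7Z,9Z)-3-((tert-butyldimethylsilyl)oxy)-11-[3-((tert-butyldimethylsilyl)oxy)-5-(hydroxymethyl)phenyl]-6-methoxy-2,10-dimethyl-5-((triethylsilyl)oxy)undeca-7,9-dienal
Conditions: iBu2AlH (5 equiv), CH2Cl2, −78 to −20 °C; aq. potassium sodium tartrate
Reagents that add atoms: none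
Why: The aluminium hydride reduces the Weinreb amide to the C5 aldehyde through the stable chelated hemiaminal and the aryl ester to the benzylic alcohol in one operation.

Step 19
Reactants: 27 the hydroxy aldehyde
Product: 28 [3-((tert-butyldimethylsilyl)oxy)-5-((2Z,4Z,6R,7R,9S,10S,11Z)-9-((tert-butyldimethylsilyl)oxy)-12-iodo-6-methoxy-2,10-dimethyl-7-((triethylsilyl)oxy)trideca-2,4,11-trien-1-yl)phenyl]methanol
Conditions: EtPPh3I, n-BuLi, THF, rt; I2, −78 °C; NaN(SiMe3)2, −20 °C; then 27, −78 to −20 °C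
Reagents that add atoms: ethyltriphenylphosphonium iodide, CC[P+](c1ccccc1)(c1ccccc1)c1ccccc1.[I-]; iodine, II
Why: Stork–Zhao-type Wittig olefination with the α-iodoethylidene ylide gives the Z-2-iodoalkene (iodine cis to C6) by kinetic cis-oxaphosphetane formation at low temperature, and the free benzylic hydroxyl is tolerated when excess ylide is used.

Step 20
Reactants: 28 the iodo alcohol; 24 3-((triethylsilyl)oxy)propanoic acid
Product: 29 the 3-((triethylsilyl)oxy)propanoate ester of 28
Conditions: EDC·HCl, DMAP (cat.), CH2Cl2, 0 °C to rt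
Reagents that add atoms: none
Why: Steglich esterification of the unhindered primary benzylic alcohol installs the C1–C3 unit.

Step 21
Reactants: 29 the silyloxy ester
Product: 30 the 3-oxopropanoate ester of 28 (seco aldehyde)
Conditions: (COCl)2, DMSO, CH2Cl2, −78 to −40 °C; Et3N, −78 to 0 °C; used crude
Reagents that add atoms: none
Why: Under Swern conditions a primary triethylsilyl ether is converted directly into the aldehyde while the secondary TES and TBS ethers stay (selective Swern oxidation of primary TES ethers).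

Step 22
Reactants: 30 the seco aldehyde
Product: 32 macrolactone with free C3 hydroxyl (C7 OTBS; C9 OTES; aryl OTBS), via alkenylchromium dichloride 31 (not isolated)
Conditions: CrCl2 (10 equiv), N-[2-(4-isopropyl-4,5-dihydrooxazol-2-yl)-6-methylphenyl]methanesulfonamide of the handedness that delivers 3S, Et3N, NiCl2 (cat.), THF/MeCN, rt, syringe pump, 2 mM
Reagents that add atoms: none
Why: Zerovalent nickel (from NiCl2 and CrCl2) inserts into the C4–I bond, the Z-alkenyl group passes with retention to trivalent chromium (31) and adds to the C3 aldehyde; this is a Nozaki–Hiyama–Kishi macrocyclisation, the standard closure for macrolide allylic alcohols, and chromium-mediated closures onto 3-oxopropanoate esters are known. The 20-membered ring closes in the 20-exo-trig mode. The new C3 stereocentre is set by the chiral oxazoline–sulfonamide ligand on chromium, which exposes the Re face of the aldehyde and so gives 3S, with little bias expected from the remote C6/C7 centres. The step needs aldehyde-over-ester chemoselectivity, which organochromium reagents provide, and ring closure over oligomerisation, which high dilution and the chain pre-bent by three Z alkenes and the arene should secure. C9 is held as a triethylsilyl ether because a C9 ketone would sit 1,6 to the alkenylchromium carbon and close a cyclohexene instead. The aldehyde is used at once because it is a 1,3-dicarbonyl compound that enolises on standing.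

Step 23
Reactants: 32 the macrocyclic allylic alcohol
Product: 33 macrolactone with C3 OTBS (C7 OTBS; C9 OTES; aryl OTBS)
Conditions: TBSOTf, 2,6-lutidine, CH2Cl2, −78 °C
Reagents that add atoms: tert-butyldimethylsilyl triflate, CC(C)(C)[Si](C)(C)OS(=O)(=O)C(F)(F)F
Why: Silylation blocks the C3 allylic alcohol so that only C9 can be oxidised.

Step 24
Reactants: 33 the fully silylated macrolactone
Product: 34 macrolactone with free C9 hydroxyl (C3 and C7 OTBS; aryl OTBS)
Conditions: pyridinium p-toluenesulfonate, MeOH/CH2Cl2, 0 °C to rt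
Reagents that add atoms: none
Why: Mild acid methanolysis removes the secondary triethylsilyl ether selectively in the presence of alkyl and aryl TBS ethers.

Step 25
Reactants: 34 the C9 alcohol
Product: 35 macrocyclic C9 ketone (C3 and C7 OTBS; aryl OTBS)
Conditions: Dess–Martin periodinane, pyridine, CH2Cl2, 0 °C to rt
Reagents that add atoms: none
Why: Buffered Dess–Martin oxidation should give the α-methoxy ketone without epimerising C10 or moving the C11=C12 alkene into conjugation.

Step 26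
Reactants: 35 the tris-silyl ketone
Product: 36 CNP0537150.3
Conditions: HF·pyridine, pyridine, THF, 0 °C to rt
Reagents that add atoms: none
Why: Buffered fluoride desilylation removes the two alkyl TBS ethers and the aryl TBS ether under weakly acidic conditions that the β-hydroxy ketone and the C10 centre should tolerate.

**Compound list**

1 | methyl 3-hydroxy-5-iodobenzoate | COC(=O)c1cc(O)cc(I)c1 | starting material
2 | methyl 3-((tert-butyldimethylsilyl)oxy)-5-iodobenzoate | COC(=O)c1cc(I)cc(O[Si](C)(C)C(C)(C)C)c1 | intermediate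
3 | prop-2-yn-1-ol | C#CCO | starting material
4 | bromomagnesium (Z)-3-(bromomagnesio)-2-methylprop-2-en-1-olate | Br[Mg]/C=C(C)\CO[Mg]Br | intermediate (not isolated)
5 | (Z)-3-iodo-2-methylprop-2-en-1-ol | OC/C(C)=C\I | intermediate
6 | (Z)-3-bromo-1-iodo-2-methylprop-1-ene | BrC/C(C)=C\I | intermediate
7 | [3-((tert-butyldimethylsilyl)oxy)-5-(methoxycarbonyl)phenyl]magnesium chloride | COC(=O)c1cc([Mg]Cl)cc(O[Si](C)(C)C(C)(C)C)c1 | intermediate (not isolated)
8 | methyl (Z)-3-((tert-butyldimethylsilyl)oxy)-5-(3-iodo-2-methylallyl)benzoate | COC(=O)c1cc(C/C(C)=C\I)cc(O[Si](C)(C)C(C)(C)C)c1 | intermediate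
9 | (R)-4-benzyl-3-propionyloxazolidin-2-one | CCC(=O)N1[C@H](Cc2ccccc2)COC1=O | starting material
10 | 3-((tert-butyldimethylsilyl)oxy)propanal | O=CCCO[Si](C)(C)C(C)(C)C | starting material
11 | dibutylboron (Z)-enolate of 9 | C/C=C(\OB(CCCC)CCCC)N1[C@H](Cc2ccccc2)COC1=O | intermediate (not isolated)
12 | (R)-4-benzyl-3-[(2R,3S)-5-((tert-butyldimethylsilyl)oxy)-3-hydroxy-2-methylpentanoyl]oxazolidin-2-one | O=C(N1[C@H](Cc2ccccc2)COC1=O)[C@H](C)[C@@H](O)CCO[Si](C)(C)C(C)(C)C | intermediate
13 | (2R,3S)-5-((tert-butyldimethylsilyl)oxy)-3-hydroxy-N-methoxy-N,2-dimethylpentanamide | CON(C)C(=O)[C@H](C)[C@@H](O)CCO[Si](C)(C)C(C)(C)C | intermediate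
14 | (2R,3S)-3,5-bis((tert-butyldimethylsilyl)oxy)-N-methoxy-N,2-dimethylpentanamide | CON(C)C(=O)[C@H](C)[C@@H](O[Si](C)(C)C(C)(C)C)CCO[Si](C)(C)C(C)(C)C | intermediate
15 | (2R,3S)-3-((tert-butyldimethylsilyl)oxy)-5-hydroxy-N-methoxy-N,2-dimethylpentanamide | CON(C)C(=O)[C@H](C)[C@@H](O[Si](C)(C)C(C)(C)C)CCO | intermediate
16 | (2R,3S)-3-((tert-butyldimethylsilyl)oxy)-N-methoxy-N,2-dimethyl-5-oxopentanamide | CON(C)C(=O)[C@H](C)[C@@H](O[Si](C)(C)C(C)(C)C)CC=O | intermediate
17 | (2R,3S,5R,6R)-3-((tert-butyldimethylsilyl)oxy)-5-hydroxy-N,6-dimethoxy-N,2-dimethyloct-7-enamide | CON(C)C(=O)[C@H](C)[C@@H](O[Si](C)(C)C(C)(C)C)C[C@@H](O)[C@H](OC)C=C | intermediate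
18 | (2R,3S,5R,6R)-3-((tert-butyldimethylsilyl)oxy)-N,6-dimethoxy-N,2-dimethyl-5-((triethylsilyl)oxy)oct-7-enamide | CON(C)C(=O)[C@H](C)[C@@H](O[Si](C)(C)C(C)(C)C)C[C@@H](O[Si](CC)(CC)CC)[C@H](OC)C=C | intermediate
19 | secondary ozonide (1,2,4-trioxolane) of 18 | CON(C)C(=O)[C@H](C)[C@@H](O[Si](C)(C)C(C)(C)C)C[C@@H](O[Si](CC)(CC)CC)[C@H](OC)C1OCOO1 | intermediate (not isolated)
20 | (2R,3S,5R,6S)-3-((tert-butyldimethylsilyl)oxy)-N,6-dimethoxy-N,2-dimethyl-7-oxo-5-((triethylsilyl)oxy)heptanamide | CON(C)C(=O)[C@H](C)[C@@H](O[Si](C)(C)C(C)(C)C)C[C@@H](O[Si](CC)(CC)CC)[C@H](OC)C=O | intermediate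
21 | (2R,3S,5R,6R)-3-((tert-butyldimethylsilyl)oxy)-N,6-dimethoxy-N,2-dimethyl-5-((triethylsilyl)oxy)oct-7-ynamide | CON(C)C(=O)[C@H](C)[C@@H](O[Si](C)(C)C(C)(C)C)C[C@@H](O[Si](CC)(CC)CC)[C@H](OC)C#C | intermediate
22 | methyl 3-hydroxypropanoate | COC(=O)CCO | starting material
23 | methyl 3-((triethylsilyl)oxy)propanoate | COC(=O)CCO[Si](CC)(CC)CC | intermediate
24 | 3-((triethylsilyl)oxy)propanoic acid | OC(=O)CCO[Si](CC)(CC)CC | intermediate
25 | enyne: methyl 3-((tert-butyldimethylsilyl)oxy)-5-[(2Z,6R,7R,9S,10R)-9-((tert-butyldimethylsilyl)oxy)-6-methoxy-11-(methoxy(methyl)amino)-2,10-dimethyl-11-oxo-7-((triethylsilyl)oxy)undec-2-en-4-yn-1-yl]benzoate | COC(=O)c1cc(C/C(C)=C\C#C[C@@H](OC)[C@H](O[Si](CC)(CC)CC)C[C@H](O[Si](C)(C)C(C)(C)C)[C@@H](C)C(=O)N(C)OC)cc(O[Si](C)(C)C(C)(C)C)c1 | intermediate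
26 | Z,Z-diene: the (2Z,4Z)-undeca-2,4-dien-1-yl analogue of 25 | COC(=O)c1cc(C/C(C)=C\C=C/[C@@H](OC)[C@H](O[Si](CC)(CC)CC)C[C@H](O[Si](C)(C)C(C)(C)C)[C@@H](C)C(=O)N(C)OC)cc(O[Si](C)(C)C(C)(C)C)c1 | intermediate
27 | (2R,3S,5R,6R,7Z,9Z)-3-((tert-butyldimethylsilyl)oxy)-11-[3-((tert-butyldimethylsilyl)oxy)-5-(hydroxymethyl)phenyl]-6-methoxy-2,10-dimethyl-5-((triethylsilyl)oxy)undeca-7,9-dienal | OCc1cc(C/C(C)=C\C=C/[C@@H](OC)[C@H](O[Si](CC)(CC)CC)C[C@H](O[Si](C)(C)C(C)(C)C)[C@@H](C)C=O)cc(O[Si](C)(C)C(C)(C)C)c1 | intermediate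
28 | [3-((tert-butyldimethylsilyl)oxy)-5-((2Z,4Z,6R,7R,9S,10S,11Z)-9-((tert-butyldimethylsilyl)oxy)-12-iodo-6-methoxy-2,10-dimethyl-7-((triethylsilyl)oxy)trideca-2,4,11-trien-1-yl)phenyl]methanol | OCc1cc(C/C(C)=C\C=C/[C@@H](OC)[C@H](O[Si](CC)(CC)CC)C[C@H](O[Si](C)(C)C(C)(C)C)[C@@H](C)/C=C(\I)C)cc(O[Si](C)(C)C(C)(C)C)c1 | intermediate
29 | 3-((triethylsilyl)oxy)propanoate ester of 28 | CC[Si](CC)(CC)OCCC(=O)OCc1cc(C/C(C)=C\C=C/[C@@H](OC)[C@H](O[Si](CC)(CC)CC)C[C@H](O[Si](C)(C)C(C)(C)C)[C@@H](C)/C=C(\I)C)cc(O[Si](C)(C)C(C)(C)C)c1 | intermediate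
30 | 3-oxopropanoate ester of 28 (seco aldehyde) | O=CCC(=O)OCc1cc(C/C(C)=C\C=C/[C@@H](OC)[C@H](O[Si](CC)(CC)CC)C[C@H](O[Si](C)(C)C(C)(C)C)[C@@H](C)/C=C(\I)C)cc(O[Si](C)(C)C(C)(C)C)c1 | intermediate
31 | Z-alkenylchromium dichloride from 30 (chromium in place of iodine at C4) | O=CCC(=O)OCc1cc(C/C(C)=C\C=C/[C@@H](OC)[C@H](O[Si](CC)(CC)CC)C[C@H](O[Si](C)(C)C(C)(C)C)[C@@H](C)/C=C(\[Cr](Cl)Cl)C)cc(O[Si](C)(C)C(C)(C)C)c1 | intermediate (not isolated)
32 | 20-membered lactone (3S,6S,7S,9R,10R; 4Z,11Z,13Z): C3 OH free; C7 OTBS; C9 OTES; aryl OTBS | CO[C@@H]1/C=C\C=C(\C)Cc2cc(O[Si](C)(C)C(C)(C)C)cc(c2)COC(=O)C[C@H](O)/C(C)=C\[C@H](C)[C@@H](O[Si](C)(C)C(C)(C)C)C[C@H]1O[Si](CC)(CC)CC | intermediate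
33 | C3 TBS ether of 32 | CO[C@@H]1/C=C\C=C(\C)Cc2cc(O[Si](C)(C)C(C)(C)C)cc(c2)COC(=O)C[C@H](O[Si](C)(C)C(C)(C)C)/C(C)=C\[C@H](C)[C@@H](O[Si](C)(C)C(C)(C)C)C[C@H]1O[Si](CC)(CC)CC | intermediate
34 | (9R)-C9 alcohol: C3 and C7 OTBS; aryl OTBS | CO[C@@H]1/C=C\C=C(\C)Cc2cc(O[Si](C)(C)C(C)(C)C)cc(c2)COC(=O)C[C@H](O[Si](C)(C)C(C)(C)C)/C(C)=C\[C@H](C)[C@@H](O[Si](C)(C)C(C)(C)C)C[C@H]1O | intermediate
35 | C9 ketone: C3 and C7 OTBS; aryl OTBS | CO[C@@H]1/C=C\C=C(\C)Cc2cc(O[Si](C)(C)C(C)(C)C)cc(c2)COC(=O)C[C@H](O[Si](C)(C)C(C)(C)C)/C(C)=C\[C@H](C)[C@@H](O[Si](C)(C)C(C)(C)C)CC1=O | intermediate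
36 | CNP0537150.3 (3S,6S,7S,10R; 4Z,11Z,13Z) | CO[C@@H]1/C=C\C=C(\C)Cc2cc(O)cc(c2)COC(=O)C[C@H](O)/C(C)=C\[C@H](C)[C@@H](O)CC1=O | target

**Totals and risks**

Total step count: 26. Longest linear sequence: 20 steps (steps 5–13, then 16–26).

Step 22 (ring closure). What may go wrong: the β-formyl ester may enolise and bind to chromium, the alkenylchromium may be protonated with loss of iodine, oligomers may form, or the ligand may give poor facial selectivity at C3. Fallback, from 28 back to 32: iodine–lithium exchange on 28 (t-BuLi, Et2O, −78 °C, one extra equivalent for the hydroxyl) and quench with DMF would give the Z-2-methyl enal F1. A Mukaiyama acetate aldol of F1 with the silyl ketene acetal of S-tert-butyl thioacetate, under Sn(OTf)2 and a chiral diamine, would form the C2–C3 bond instead and give the (3S)-β-hydroxy thioester F2. Thiophilic activation of F2 with AgOCOCF3 and Na2HPO4 at high dilution would lactonise onto the benzylic hydroxyl and return to 32.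

Step 19 (iodoalkene). What may go wrong: erosion of Z selectivity, epimerisation at C6 by enolisation of the α-branched aldehyde, or decomposition of the iodo ylide before it reacts. Fallback, from 27 back to 28: (dibromomethyl)triphenylphosphonium bromide and KOtBu would convert 27 into the 1,1-dibromoalkene F3. Palladium-catalysed Negishi coupling (MeZnCl, Pd(PtBu3)2) replaces only the bromine trans to C6 and would give the Z-2-bromoalkene F4. Bromine–lithium exchange on F4 (t-BuLi, −78 °C) and iodinolysis would give 28.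

Step 10 (C10 stereocentre). What may go wrong: incomplete reagent control over the β-silyloxy aldehyde, which would give the C10 epimer, or incomplete metalation of the allyl ether. Fallback, from 16 back to 20: an Evans syn-glycolate aldol of 16 with (S)-4-benzyl-3-(methoxyacetyl)oxazolidin-2-one (Bu2BOTf, Et3N) would give the imide F5 with C10 set by the auxiliary. TESOTf would give the silyl ether F6. LiBH4 with MeOH should reduce the imide in preference to the Weinreb amide and give the primary alcohol F7, and Dess–Martin oxidation of F7 would give 20.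

**Further compounds**

F1 | step 22 | Z-enal: 28 with CHO in place of iodine at C4 | OCc1cc(C/C(C)=C\C=C/[C@@H](OC)[C@H](O[Si](CC)(CC)CC)C[C@H](O[Si](C)(C)C(C)(C)C)[C@@H](C)/C=C(\C=O)C)cc(O[Si](C)(C)C(C)(C)C)c1
F2 | step 22 | S-tert-butyl (3S)-3-hydroxy thioester (acetate aldol adduct of F1) | OCc1cc(C/C(C)=C\C=C/[C@@H](OC)[C@H](O[Si](CC)(CC)CC)C[C@H](O[Si](C)(C)C(C)(C)C)[C@@H](C)/C=C(\[C@@H](O)CC(=O)SC(C)(C)C)C)cc(O[Si](C)(C)C(C)(C)C)c1
F3 | step 19 | 1,1-dibromoalkene from 27 | OCc1cc(C/C(C)=C\C=C/[C@@H](OC)[C@H](O[Si](CC)(CC)CC)C[C@H](O[Si](C)(C)C(C)(C)C)[C@@H](C)C=C(Br)Br)cc(O[Si](C)(C)C(C)(C)C)c1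
F4 | step 19 | Z-2-bromoalkene analogue of 28 | OCc1cc(C/C(C)=C\C=C/[C@@H](OC)[C@H](O[Si](CC)(CC)CC)C[C@H](O[Si](C)(C)C(C)(C)C)[C@@H](C)/C=C(\Br)C)cc(O[Si](C)(C)C(C)(C)C)c1
F5 | step 10 | syn-glycolate aldol imide (C9 OH; C10 OMe; (S)-benzyloxazolidinone at C11) | CON(C)C(=O)[C@H](C)[C@@H](O[Si](C)(C)C(C)(C)C)C[C@@H](O)[C@H](OC)C(=O)N1[C@@H](Cc2ccccc2)COC1=O
F6 | step 10 | C9 triethylsilyl ether of F5 | CON(C)C(=O)[C@H](C)[C@@H](O[Si](C)(C)C(C)(C)C)C[C@@H](O[Si](CC)(CC)CC)[C@H](OC)C(=O)N1[C@@H](Cc2ccccc2)COC1=O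
F7 | step 10 | C11 primary alcohol | CON(C)C(=O)[C@H](C)[C@@H](O[Si](C)(C)C(C)(C)C)C[C@@H](O[Si](CC)(CC)CC)[C@H](OC)CO
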